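**Assumption:** the target is the briarane of the given SMILES, (1S,2R,5Z,7S,9R,10S,14S) in briarane numbering. Labels C1–C20 below follow that numbering (C15, C16, C20 = methyls on C1, C5, C11; C17 = lactone α-carbon).

## Retrosynthetic overview

1. The ten-membered ring is closed last, at C8–C9, by Nozaki–Hiyama–Kishi addition of a β-iodobutenolide to a C9 aldehyde; this also delivers the free 9-OH.
2. The cyclohexene (C11=C12, C14–OAc) comes from reductive opening of a 7-oxanorbornene, whose ether bridge masks the C14 oxygen until C2 has been reduced and butanoylated.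
3. The 7-oxanorbornene comes from an enantioselective Diels–Alder reaction of 2-methylfuran with a mesaconic imide/thioester, which sets C1 (quaternary), C10, C14 and the trans C2/C9 relationship in one step.
4. C2–C3 is made by Fukuyama coupling with a Z-alkenyl allenoate zinc reagent from anhydromevalonolactone (C7 stored as allene axial chirality); iodolactonisation then gives the butenolide.
5. Ring order: six-membered carbocycle (as oxanorbornene), then butenolide, then ten-membered ring.

## Route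

**Step 1**
Reactants: 1 mesaconic acid [(E)-2-methylbut-2-enedioic acid]
Product: 2 mesaconyl dichloride [(E)-2-methylbut-2-enedioyl dichloride]
Conditions: (COCl)2, cat. DMF, CH2Cl2, 0 °C → rt
Reagents that add atoms: oxalyl chloride, O=C(Cl)C(=O)Cl
Why: Acid chloride formation through the Vilsmeier-type chloroiminium catalyst runs at or below room temperature, so the E-alkene is not isomerised to the citraconic (Z) series.

**Step 2**
Reactants: 2 mesaconyl dichloride; 3 1,3-oxazolidin-2-one
Product: 6 S-ethyl (E)-2-methyl-4-oxo-4-(2-oxo-1,3-oxazolidin-3-yl)but-2-enethioate, via lithium oxazolidinide 4 (not isolated), via mono-imide acyl chloride 5 (not isolated)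
Conditions: 3, n-BuLi, THF, −78 °C; added to 2, THF, −78 °C; then EtSH (1.0 equiv), pyridine, −78 → −20 °C
Reagents that add atoms: ethanethiol, CCS
Why: Sequential nucleophilic acyl substitution: the bulky lithium oxazolidinide takes the less hindered acyl chloride (on the CH carbon; the other is shielded by the α-methyl group), and one equivalent of thiol at low temperature then thioesterifies the remaining acyl chloride faster than thia-Michael addition; the minor regioisomer is removed by crystallisation.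

**Step 3**
Reactants: 6 S-ethyl (E)-2-methyl-4-oxo-4-(2-oxo-1,3-oxazolidin-3-yl)but-2-enethioate; 7 2-methylfuran
Product: 8 S-ethyl (1S,2R,3R,4R)-2,4-dimethyl-3-(2-oxo-1,3-oxazolidine-3-carbonyl)-7-oxabicyclo[2.2.1]hept-5-ene-2-carbothioate
Conditions: [Cu((R,R)-t-Bu-box)](SbF6)2 (10 mol %; t-Bu-box = 2,2′-(propane-2,2-diyl)bis(4-tert-butyl-4,5-dihydrooxazole)), 7 (10 equiv), CH2Cl2, 3 Å MS, −78 → −50 °C
Reagents that add atoms: none
Why: Proposed new method: enantioselective furan Diels–Alder reaction in which the square-planar divalent copper bis(oxazoline) cation chelates the s-cis imide and exposes its α-Si face; the most nucleophilic furan carbon (C5, future C14) bonds to the β-carbon (future C1), the activated imide goes endo, and the E geometry becomes the trans C2/C9 relationship, so C1 (quaternary), C10, C14 and bridgehead C11 are set at once; the closest known reactions are this catalyst's furan cycloaddition with 3-acryloyl-2-oxazolidinone and its cycloadditions of fumaroyl imides, the new elements being the β,β-disubstituted dienophile and 2-methylfuran.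

**Step 4**
Reactants: 9 anhydromevalonolactone [4-methyl-5,6-dihydro-2H-pyran-2-one]
Product: 10 (Z)-5-hydroxy-N-methoxy-N,3-dimethylpent-2-enamide
Conditions: MeNH(OMe)·HCl, Me3Al, CH2Cl2, 0 °C → rt
Reagents that add atoms: N,O-dimethylhydroxylamine hydrochloride, CNOC.Cl
Why: Weinreb amidation of the lactone by the aluminium amide opens the ring by acyl–oxygen cleavage only, so the Z geometry enforced by the six-membered ring passes unchanged into the open chain.

**Step 5**
Reactants: 10 (Z)-5-hydroxy-N-methoxy-N,3-dimethylpent-2-enamide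
Product: 11 (Z)-5-iodo-N-methoxy-N,3-dimethylpent-2-enamide
Conditions: I2, PPh3, imidazole, CH2Cl2, 0 °C
Reagents that add atoms: iodine, II
Why: Appel reaction: SN2 displacement of the primary alkoxyphosphonium ion by iodide under neutral conditions leaves the Z-enamide untouched.

**Step 6**
Reactants: 11 (Z)-5-iodo-N-methoxy-N,3-dimethylpent-2-enamide
Product: 12 (Z)-8-iodo-6-methyloct-5-en-2-yn-4-one
Conditions: MeC≡CMgBr, THF, −78 → 0 °C
Reagents that add atoms: 1-propynylmagnesium bromide, CC#C[Mg]Br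
Why: Weinreb ketone synthesis: the magnesium-chelated tetrahedral adduct stops at the ketone stage, and the primary iodide does not react with the alkynyl Grignard reagent at low temperature.

**Step 7**
Reactants: 12 (Z)-8-iodo-6-methyloct-5-en-2-yn-4-one
Product: 13 (4R,5Z)-8-iodo-6-methyloct-5-en-2-yn-4-ol
Conditions: RuCl[(R,R)-TsDPEN](p-cymene) (2 mol %), i-PrOH, rt
Reagents that add atoms: none
Why: Noyori asymmetric transfer hydrogenation of an alkynyl ketone: the alkyne takes the site favoured by the CH/π contact with the p-cymene ligand and the bulky Z-alkenyl group the open site, so the (R,R)-catalyst gives the (R)-alcohol without reducing C=C or C≡C; this centre later becomes C7.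

**Step 8**
Reactants: 13 (4R,5Z)-8-iodo-6-methyloct-5-en-2-yn-4-ol
Product: 14 methyl (4R,5Z)-8-iodo-6-methyloct-5-en-2-yn-4-yl carbonate
Conditions: ClCO2Me, pyridine, CH2Cl2, 0 °C
Reagents that add atoms: methyl chloroformate, COC(=O)Cl
Why: Carbonate formation (O-acylation) turns the doubly activated alcohol into a leaving group that, unlike the mesylate, is stable enough to isolate.

**Step 9**
Reactants: 14 methyl (4R,5Z)-8-iodo-6-methyloct-5-en-2-yn-4-yl carbonate
Product: 15 methyl (Sa,5Z)-8-iodo-2,6-dimethylocta-2,3,5-trienoate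
Conditions: Pd2(dba)3 (2.5 mol %), PPh3 (10 mol %), CO (1 atm), MeOH/THF, rt
Reagents that add atoms: carbon monoxide, [C-]#[O+]
Why: Tsuji carbonylation of a propargylic carbonate: zerovalent palladium ionises the carbonate by anti SN2′ attack to an allenylpalladium species, CO inserts with retention and the methoxide released on decarboxylation completes the ester, so the (R)-centre becomes the (Sa)-allene (centre-to-axis chirality transfer).

**Step 10**
Reactants: 15 methyl (Sa,5Z)-8-iodo-2,6-dimethylocta-2,3,5-trienoate; 8 S-ethyl (1S,2R,3R,4R)-2,4-dimethyl-3-(2-oxo-1,3-oxazolidine-3-carbonyl)-7-oxabicyclo[2.2.1]hept-5-ene-2-carbothioate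
Product: 17 methyl (Sa,5Z)-8-[(1S,2R,3R,4R)-2,4-dimethyl-3-(2-oxo-1,3-oxazolidine-3-carbonyl)-7-oxabicyclo[2.2.1]hept-5-en-2-yl]-2,6-dimethyl-8-oxoocta-2,3,5-trienoate, via alkylzinc iodide 16 (not isolated)
Conditions: 15, Zn dust (TMSCl-activated), LiCl, THF, 35 °C; then 8, PdCl2(PPh3)2 (5 mol %), THF/toluene, rt
Reagents that add atoms: none
Why: Fukuyama coupling: zinc inserts into the primary C–I bond and the alkylzinc iodide couples with the thioester under palladium catalysis to stop at the ketone (C2–C3 bond); the imide, allenoate and strained alkene are tolerated and no stereocentre is touched.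

**Step 11**
Reactants: 17 methyl (Sa,5Z)-8-[(1S,2R,3R,4R)-2,4-dimethyl-3-(2-oxo-1,3-oxazolidine-3-carbonyl)-7-oxabicyclo[2.2.1]hept-5-en-2-yl]-2,6-dimethyl-8-oxoocta-2,3,5-trienoate
Product: 18 methyl (Sa,5Z,8R)-8-[(1S,2S,3R,4R)-2,4-dimethyl-3-(2-oxo-1,3-oxazolidine-3-carbonyl)-7-oxabicyclo[2.2.1]hept-5-en-2-yl]-8-hydroxy-2,6-dimethylocta-2,3,5-trienoate
Conditions: Zn(BH4)2, Et2O, −40 °C
Reagents that add atoms: none
Why: Chelation-controlled (Cram chelate) ketone reduction: zinc bridges the C2 carbonyl oxygen and the bridging ether oxygen on C14, C10 then stands perpendicular to the carbonyl plane and hydride enters from the opposite face, giving the (2R)-alcohol (1,3-syn to the C14 oxygen); imide and allenoate are not reduced at −40 °C.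

**Step 12**
Reactants: 18 methyl (Sa,5Z,8R)-8-[(1S,2S,3R,4R)-2,4-dimethyl-3-(2-oxo-1,3-oxazolidine-3-carbonyl)-7-oxabicyclo[2.2.1]hept-5-en-2-yl]-8-hydroxy-2,6-dimethylocta-2,3,5-trienoate
Product: 19 methyl (Sa,5Z,8R)-8-(butanoyloxy)-8-[(1S,2S,3R,4R)-2,4-dimethyl-3-(2-oxo-1,3-oxazolidine-3-carbonyl)-7-oxabicyclo[2.2.1]hept-5-en-2-yl]-2,6-dimethylocta-2,3,5-trienoate
Conditions: n-PrCOCl, pyridine, CH2Cl2, 0 °C → rt
Reagents that add atoms: butanoyl chloride, CCCC(=O)Cl
Why: Esterification of the hindered secondary alcohol with the acid chloride in pyridine; the trans-disposed imide cannot lactonise onto the C2 oxygen and the weak base leaves the allenoate and the imide α-proton alone.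

**Step 13**
Reactants: 19 methyl (Sa,5Z,8R)-8-(butanoyloxy)-8-[(1S,2S,3R,4R)-2,4-dimethyl-3-(2-oxo-1,3-oxazolidine-3-carbonyl)-7-oxabicyclo[2.2.1]hept-5-en-2-yl]-2,6-dimethylocta-2,3,5-trienoate
Product: 20 (1R,4Z)-1-[(1S,2S,3R,4R)-2,4-dimethyl-3-(2-oxo-1,3-oxazolidine-3-carbonyl)-7-oxabicyclo[2.2.1]hept-5-en-2-yl]-5-[(2S)-3-iodo-4-methyl-5-oxo-2,5-dihydrofuran-2-yl]-4-methylpent-4-en-1-yl butanoate
Conditions: I2 (1.5 equiv), MeCN, 0 °C → rt; Na2S2O3 work-up
Reagents that add atoms: iodine, II
Why: Iodolactonisation of a 2,3-allenoate: iodine activates the C7=C8 bond, the ester carbonyl oxygen closes onto C7 from its own side in the ester plane and iodide removes the O-methyl group, so the (Sa)-axis becomes the (7S)-centre (axis-to-centre transfer) and the β-iodobutenolide needed for ring closure is formed; the electron-rich vinylallene reacts before the oxanorbornene alkene.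

**Step 14**
Reactants: 20 (1R,4Z)-1-[(1S,2S,3R,4R)-2,4-dimethyl-3-(2-oxo-1,3-oxazolidine-3-carbonyl)-7-oxabicyclo[2.2.1]hept-5-en-2-yl]-5-[(2S)-3-iodo-4-methyl-5-oxo-2,5-dihydrofuran-2-yl]-4-methylpent-4-en-1-yl butanoate
Product: 21 (1R,4Z)-1-[(1S,2S,6S)-6-acetoxy-1,3-dimethyl-2-(2-oxo-1,3-oxazolidine-3-carbonyl)cyclohex-3-en-1-yl]-5-[(2S)-3-iodo-4-methyl-5-oxo-2,5-dihydrofuran-2-yl]-4-methylpent-4-en-1-yl butanoate
Conditions: Ac2O (3 equiv), Et3SiH (5 equiv), TMSOTf (0.3 equiv), CH2Cl2, −78 → −40 °C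
Reagents that add atoms: acetic anhydride, CC(=O)OC(C)=O
Why: Proposed new method: reductive SN1′-type bridge opening in which acetyl triflate formed in situ acylates the strained bridging oxygen, the tertiary allylic C11–O bond ionises (C14–O is never broken, so C14 keeps its configuration and emerges as the acetate) and triethylsilane delivers hydride to the less substituted allyl terminus C13, leaving the trisubstituted C11=C12 alkene; the closest known reactions are silane/Lewis acid ionic hydrogenation of allylic and tertiary ethers and acetic anhydride/Lewis acid cleavage of 7-oxanorbornanes.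

**Step 15**
Reactants: 21 (1R,4Z)-1-[(1S,2S,6S)-6-acetoxy-1,3-dimethyl-2-(2-oxo-1,3-oxazolidine-3-carbonyl)cyclohex-3-en-1-yl]-5-[(2S)-3-iodo-4-methyl-5-oxo-2,5-dihydrofuran-2-yl]-4-methylpent-4-en-1-yl butanoate
Product: 22 (1R,4Z)-1-[(1S,2S,6S)-6-acetoxy-2-formyl-1,3-dimethylcyclohex-3-en-1-yl]-5-[(2S)-3-iodo-4-methyl-5-oxo-2,5-dihydrofuran-2-yl]-4-methylpent-4-en-1-yl butanoate
Conditions: Cp2Zr(H)Cl (1.8 equiv), THF, rt, 15 min
Reagents that add atoms: none
Why: Schwartz reduction: hydrozirconation of the exocyclic imide carbonyl gives a zirconated N,O-hemiaminal that releases the aldehyde and the oxazolidinone on work-up, faster than esters, the lactone or trisubstituted alkenes react and under neutral conditions, so C10 is kept; the crude β,γ-unsaturated aldehyde is used at once.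

**Step 16**
Reactants: 22 (1R,4Z)-1-[(1S,2S,6S)-6-acetoxy-2-formyl-1,3-dimethylcyclohex-3-en-1-yl]-5-[(2S)-3-iodo-4-methyl-5-oxo-2,5-dihydrofuran-2-yl]-4-methylpent-4-en-1-yl butanoate
Product: 24 (1S,2R,5Z,7S,9R,10S,14S)-14-acetoxy-2-butanoyloxy-9-hydroxybriara-5,8(17),11-trien-18,7-olide (CNP0293221.1), via alkenylchromium dichloride 23 (not isolated)
Conditions: CrCl2 (8 equiv), NiCl2 (2 mol %), DMSO/THF 3:1, 2 mM, rt
Reagents that add atoms: none
Why: Nozaki–Hiyama–Kishi reaction: nickel-catalysed insertion into the activated alkenyl iodide and transmetalation to chromium give an alkenylchromium species that adds only to the aldehyde under neutral conditions and, at high dilution, closes the ten-membered ring; the tether lets the alkenyl carbon reach the aldehyde only from the C1 side with the carbonyl oxygen turned outward, which is expected (not proven) to give the (9R)-alcohol.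

## Compound list

1 | mesaconic acid, (E)-2-methylbut-2-enedioic acid | OC(=O)/C=C(\C)C(=O)O | starting material
2 | mesaconyl dichloride, (E)-2-methylbut-2-enedioyl dichloride | ClC(=O)/C=C(\C)C(=O)Cl | intermediate
3 | 1,3-oxazolidin-2-one | O=C1NCCO1 | starting material
4 | lithium 2-oxo-1,3-oxazolidin-3-ide | [Li+].O=C1[N-]CCO1 | intermediate
5 | (E)-2-methyl-4-oxo-4-(2-oxo-1,3-oxazolidin-3-yl)but-2-enoyl chloride | ClC(=O)/C(C)=C/C(=O)N1CCOC1=O | intermediate
6 | S-ethyl (E)-2-methyl-4-oxo-4-(2-oxo-1,3-oxazolidin-3-yl)but-2-enethioate | CCSC(=O)/C(C)=C/C(=O)N1CCOC1=O | intermediate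
7 | 2-methylfuran | Cc1ccco1 | starting material
8 | S-ethyl (1S,2R,3R,4R)-2,4-dimethyl-3-(2-oxo-1,3-oxazolidine-3-carbonyl)-7-oxabicyclo[2.2.1]hept-5-ene-2-carbothioate; thioester exo, 2-methyl endo, imide endo; bicyclo C1, C2, C3, C4 = target C14, C1, C10, C11 | CCSC(=O)[C@@]1(C)[C@H]2O[C@](C)(C=C2)[C@@H]1C(=O)N1CCOC1=O | intermediate
9 | anhydromevalonolactone, 4-methyl-5,6-dihydro-2H-pyran-2-one | CC1=CC(=O)OCC1 | starting material
10 | (Z)-5-hydroxy-N-methoxy-N,3-dimethylpent-2-enamide | OCC/C(C)=C\C(=O)N(C)OC | intermediate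
11 | (Z)-5-iodo-N-methoxy-N,3-dimethylpent-2-enamide | ICC/C(C)=C\C(=O)N(C)OC | intermediate
12 | (Z)-8-iodo-6-methyloct-5-en-2-yn-4-one | CC#CC(=O)/C=C(C)\CCI | intermediate
13 | (4R,5Z)-8-iodo-6-methyloct-5-en-2-yn-4-ol | CC#C[C@H](O)/C=C(C)\CCI | intermediate
14 | methyl (4R,5Z)-8-iodo-6-methyloct-5-en-2-yn-4-yl carbonate | CC#C[C@H](OC(=O)OC)/C=C(C)\CCI | intermediate
15 | methyl (Sa,5Z)-8-iodo-2,6-dimethylocta-2,3,5-trienoate; (Sa) = P-helical allene | COC(=O)C(C)=[C@@]=C([H])/C=C(C)\CCI | intermediate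
16 | [(Sa,3Z)-8-methoxy-3,7-dimethyl-8-oxoocta-3,5,6-trien-1-yl]zinc iodide | COC(=O)C(C)=[C@@]=C([H])/C=C(C)\CC[Zn]I | intermediate
17 | methyl (Sa,5Z)-8-[(1S,2R,3R,4R)-2,4-dimethyl-3-(2-oxo-1,3-oxazolidine-3-carbonyl)-7-oxabicyclo[2.2.1]hept-5-en-2-yl]-2,6-dimethyl-8-oxoocta-2,3,5-trienoate | COC(=O)C(C)=[C@@]=C([H])/C=C(C)\CCC(=O)[C@@]1(C)[C@H]2O[C@](C)(C=C2)[C@@H]1C(=O)N1CCOC1=O | intermediate
18 | methyl (Sa,5Z,8R)-8-[(1S,2S,3R,4R)-2,4-dimethyl-3-(2-oxo-1,3-oxazolidine-3-carbonyl)-7-oxabicyclo[2.2.1]hept-5-en-2-yl]-8-hydroxy-2,6-dimethylocta-2,3,5-trienoate | COC(=O)C(C)=[C@@]=C([H])/C=C(C)\CC[C@@H](O)[C@@]1(C)[C@H]2O[C@](C)(C=C2)[C@@H]1C(=O)N1CCOC1=O | intermediate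
19 | methyl (Sa,5Z,8R)-8-(butanoyloxy)-8-[(1S,2S,3R,4R)-2,4-dimethyl-3-(2-oxo-1,3-oxazolidine-3-carbonyl)-7-oxabicyclo[2.2.1]hept-5-en-2-yl]-2,6-dimethylocta-2,3,5-trienoate | COC(=O)C(C)=[C@@]=C([H])/C=C(C)\CC[C@@H](OC(=O)CCC)[C@@]1(C)[C@H]2O[C@](C)(C=C2)[C@@H]1C(=O)N1CCOC1=O | intermediate
20 | (1R,4Z)-1-[(1S,2S,3R,4R)-2,4-dimethyl-3-(2-oxo-1,3-oxazolidine-3-carbonyl)-7-oxabicyclo[2.2.1]hept-5-en-2-yl]-5-[(2S)-3-iodo-4-methyl-5-oxo-2,5-dihydrofuran-2-yl]-4-methylpent-4-en-1-yl butanoate | CC1=C(I)[C@@H](OC1=O)/C=C(C)\CC[C@@H](OC(=O)CCC)[C@@]2(C)[C@H]3O[C@](C)(C=C3)[C@@H]2C(=O)N2CCOC2=O | intermediate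
21 | (1R,4Z)-1-[(1S,2S,6S)-6-acetoxy-1,3-dimethyl-2-(2-oxo-1,3-oxazolidine-3-carbonyl)cyclohex-3-en-1-yl]-5-[(2S)-3-iodo-4-methyl-5-oxo-2,5-dihydrofuran-2-yl]-4-methylpent-4-en-1-yl butanoate | CC1=C(I)[C@@H](OC1=O)/C=C(C)\CC[C@@H](OC(=O)CCC)[C@@]2(C)[C@@H](OC(C)=O)CC=C(C)[C@@H]2C(=O)N2CCOC2=O | intermediate
22 | (1R,4Z)-1-[(1S,2S,6S)-6-acetoxy-2-formyl-1,3-dimethylcyclohex-3-en-1-yl]-5-[(2S)-3-iodo-4-methyl-5-oxo-2,5-dihydrofuran-2-yl]-4-methylpent-4-en-1-yl butanoate | CC1=C(I)[C@@H](OC1=O)/C=C(C)\CC[C@@H](OC(=O)CCC)[C@@]2(C)[C@@H](OC(C)=O)CC=C(C)[C@@H]2C=O | intermediate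
23 | alkenylchromium dichloride of 22 (CrCl2 in place of iodine on the butenolide β-carbon C8) | CC1=C([Cr](Cl)Cl)[C@@H](OC1=O)/C=C(C)\CC[C@@H](OC(=O)CCC)[C@@]2(C)[C@@H](OC(C)=O)CC=C(C)[C@@H]2C=O | intermediate
24 | (1S,2R,5Z,7S,9R,10S,14S)-14-acetoxy-2-butanoyloxy-9-hydroxybriara-5,8(17),11-trien-18,7-olide (CNP0293221.1) | CCCC(=O)O[C@@H]1CC/C(C)=C\[C@@H]2OC(=O)C(C)=C2[C@H](O)[C@H]2C(C)=CC[C@H](OC(C)=O)[C@@]21C | target

## Summary

Total step count: 16.
Longest linear sequence: 13 steps (steps 4–9, then 10–16).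

The three steps most likely to fail:

**Step 3 (catalytic asymmetric Diels–Alder).** The β,β-disubstituted dienophile may be too slow, 2-methylfuran may divert to Friedel–Crafts products, or the adduct may revert. The fallback sets out from 7 and comes back at 8.
- 2-Methylfuran 7 and commercial citraconic anhydride are kept neat at room temperature for several days. This thermal, reversible, exo-selective Diels–Alder reaction accumulates the less congested regioisomer and gives racemic exo-3a,7-dimethyl-3a,4,7,7a-tetrahydro-4,7-epoxy-2-benzofuran-1,3-dione F1.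
- Lithium oxazolidinide 4 (THF, −78 °C) opens the anhydride at the less hindered carbonyl, the one on C10. Crystallisation of the 1-phenylethylammonium salt (with the amine enantiomer that deposits the isomer shown) gives one enantiomer of the exo,exo imide acid F2.
- LiN(SiMe3)2 (2.1 equiv, −78 °C) followed by kinetic protonation of the imide enolate from the exo face (AcOH, −78 °C) turns the imide endo and gives the trans imide acid F3.
- Thioesterification (EtSH, DCC, cat. DMAP) then gives 8.

**Step 14 (reductive bridge opening).** Hydride may go to C11, the allyl cation may lose the C10 proton, or the acylating agent may attack the side-chain alkene. The fallback sets out from 20 and comes back at 21.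
- Diimide (potassium azodicarboxylate, AcOH, MeOH, rt) saturates only the strained C12=C13 bond and gives the 7-oxanorbornane F4.
- Ac2O with BF3·OEt2 (CH2Cl2, −20 °C) then cleaves the tertiary C11–O bond by an E1 pathway with loss of H-12. This gives the C14 acetate and the C11=C12 alkene of 21 by elimination instead of reduction.

**Step 16 (ring closure and C9 configuration).** The strained trans-fused ten-membered ring may not close, or the 9-epimer may form. The fallback sets out from 21, so step 15 is skipped, and comes back at 24.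
- Iodine–magnesium exchange (i-PrMgCl·LiCl, THF, −78 °C) gives an alkenylmagnesium that acylates intramolecularly on the oxazolidinone imide. The chelated tetrahedral adduct prevents over-addition, and the product is the macrocyclic C9 ketone F5.
- Reduction under Luche conditions (NaBH4, CeCl3·7H2O, MeOH, −78 °C), or with a CBS oxazaborolidine of the appropriate hand if substrate control is poor, gives 24.

## Further compounds

F1 | step 3 | racemic exo-3a,7-dimethyl-3a,4,7,7a-tetrahydro-4,7-epoxy-2-benzofuran-1,3-dione (enantiomer shown is the one carried on) | O=C1OC(=O)[C@@]2(C)[C@H]3O[C@](C)(C=C3)[C@@H]12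
F2 | step 3 | exo,exo imide acid: 2,4-dimethyl-3-exo-(2-oxo-1,3-oxazolidine-3-carbonyl)-7-oxabicyclo[2.2.1]hept-5-ene-2-exo-carboxylic acid, resolved | OC(=O)[C@@]1(C)[C@H]2O[C@](C)(C=C2)[C@H]1C(=O)N1CCOC1=O
F3 | step 3 | trans imide acid: 2,4-dimethyl-3-endo-(2-oxo-1,3-oxazolidine-3-carbonyl)-7-oxabicyclo[2.2.1]hept-5-ene-2-exo-carboxylic acid | OC(=O)[C@@]1(C)[C@H]2O[C@](C)(C=C2)[C@@H]1C(=O)N1CCOC1=O
F4 | step 14 | 5,6-dihydro derivative of 20 (7-oxabicyclo[2.2.1]heptane in place of the hept-5-ene) | CC1=C(I)[C@@H](OC1=O)/C=C(C)\CC[C@@H](OC(=O)CCC)[C@@]2(C)[C@H]3O[C@](C)(CC3)[C@@H]2C(=O)N2CCOC2=O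
F5 | step 16 | 9-oxo analogue of 24: (1S,2R,5Z,7S,10S,14S)-14-acetoxy-2-butanoyloxy-9-oxobriara-5,8(17),11-trien-18,7-olide | CCCC(=O)O[C@@H]1CC/C(C)=C\[C@@H]2OC(=O)C(C)=C2C(=O)[C@H]2C(C)=CC[C@H](OC(C)=O)[C@@]21C
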